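All runs stem from a simulated flask with made-up constants.

Late in the south-west run the target climbs slowly: 84.7 mM stands at 50 min, less than the 93.6 mM of the east run, which has the same substrate charge and a third of the reagent.

| flask | substrate | reagent | free catalyst | time |
|---|---|---|---|---|
| east | 100 mM | 250 mM | 10.0 mM |  |
| north | 50.0 mM | 200 mM | 10.0 mM |  |
| south-west | 100 mM | 750 mM | 10.0 mM |  |
| south | 150 mM | 250 mM | 10.0 mM |  |
| north-east | 300 mM | 750 mM | 10.0 mM | 50 min |

| east run: time / min | east run: [target] / mM | north run: time / min | north run: [target] / mM | south-west run: time / min | south-west run: [target] / mM | south run: time / min | south run: [target] / mM |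
|---|---|---|---|---|---|---|---|
| 2.0 | 5.0 | 2.0 | 3.2 | 2.0 | 4.2 | 2.0 | 4.3 |
| 3.8 | 9.9 | 3.8 | 6.5 | 3.8 | 10.7 | 3.8 | 9.2 |
| 7.2 | 18.9 | 7.2 | 13.9 | 7.2 | 19.9 | 7.2 | 18.8 |
| 14 | 37.0 | 14 | 25.3 | 14 | 36.7 | 14 | 38.2 |
| 26 | 63.7 | 26 | 39.6 | 26 | 60.0 | 26 | 67.8 |
| 50 | 93.6 | 50 | 49.6 | 50 | 84.7 | 50 | 115.9 |

(standard deviation of a reading: 0.8 mM)

- Overall: substrate + reagent -> target, with free catalyst as catalyst.
- Constant volume, constant temperature.
- Bound and free are read together.
- "The second partner" is reagent.
- An order is taken over about fifteen percent of the charge, up and down.

1. how the opening rate goes with [substrate] round the charge of the east run: the exponent of the rate at two percent of substrate gone to target (one fixed amount of target, the same in the runs compared)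
2. how the opening rate goes with [reagent] round the charge of the east run: the exponent of the rate at two percent of substrate gone to target
3. the north run starts with 50.0 mM less of substrate and of reagent than the east run, and with no target. Compared where both hold the same amount of substrate, once fifteen percent of what the north run was charged with has turned into target, is the north run faster, slower or alike (within a tenth)?
4. target in the north-east run at 50 min, as a share of the substrate charged

Follow one molecule of substrate, bound and free counted together. Each minute it either turns into target or waits. Its chance per minute can be written as V/(h + [substrate]), where V is a ceiling rate. Summed over the run, this gives a clock: the time to a target P is P plus h·ln(charge/(charge − P)), all divided by V.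

Two south-west readings, at 14 min and 50 min, give the knee, the [substrate] at which the rate is 50.0% of its ceiling (an apparent Michaelis constant), as 190 mM, with a ceiling of 8.82 mM min⁻¹. This is a rough reading, since it rests on a small difference between two logarithmic terms. The north run, read at 14 min and 26 min, gives a knee of 28.3 mM and a ceiling of 3.24 mM min⁻¹, so the south-west knee is higher.

Now the question turned round. The north-east run has the reagent charge of the south-west run, so it borrows that knee, though its substrate charge of 300 mM lies beyond the 100 mM that the knee was read on. On this clock, to stand below 50.0% of its charge at 50 min, the north-east run would need a ceiling under 5.63 mM min⁻¹. The south-west ceiling is higher. On this clock the north-east run passes 50.0% at 31.9 min and reaches 70.0% at 49.7 min, so the reckoning here commits to about 70.0%.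

The forecast gives 0.2 for the order in substrate, 0 for the order in reagent, slower for the north run, and 47%, which is lower than the reckoning here. Its ground for the last figure: “North-east should hold near 2.8 mM/min, giving about 140 mM, or about 47%.”

The simulation gives 0.23, 0.50, alike and 77.7%.

    free catalyst + substrate → catalyst-substrate complex (46.62 M⁻¹ min⁻¹)
    catalyst-substrate complex + reagent → loaded catalyst (2.868 M⁻¹ min⁻¹)
    loaded catalyst → target + free catalyst (23.10 min⁻¹)
    free catalyst + impurity → spent catalyst
    substrate + reagent ⇌ idle substrate-reagent adduct, settled at all times (11.10 M⁻¹)

The clock with the knee of 190 mM puts that share at 58.8 min, against the 50 min of the north-east run. In the south-west run the same clock gives 9.03 min for a quarter of the charge, and the simulated time is 8.99 min. At 50 min the north-east run stands short of its full charge because of the idle substrate-reagent adduct: without this parking the run gives >99.9% instead of 77.7%.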